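**Retrosynthetic overview**
- Remove the two MOM groups, then cut the aryl–C(=O) bond: a C6-lithiated 5,7-bis(MOM-oxy)-2,2-dimethylchroman plus the Weinreb amide of 3-(2,2-dimethylchroman-6-yl)propanoic acid.
- Left chroman: deoxygenate 5,7-dihydroxy-2,2-dimethylchroman-4-one, whose pyranone ring closes by intramolecular oxa-Michael addition of a phenol onto an aryl enone made from phloroglucinol and 3-methylbut-2-enoic acid.
- Right chroman: Heck reaction and hydrogenation on 6-bromo-2,2-dimethylchroman, obtained from 6-bromo-2,2-dimethylchroman-4-one; that ring closes the same way (aldol condensation with acetone, then intramolecular oxa-Michael).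
- Ring order: each pyran ring is built on its own benzene ring in a separate branch; the two halves are joined in the second-to-last step.

Assumption: the target has no stereocentre (it is achiral), so no enantiocontrol is needed; "chroman" means 3,4-dihydro-2H-1-benzopyran.

**Route**

Step 1
Reactants: 1 phloroglucinol (benzene-1,3,5-triol); 2 3-methylbut-2-enoic acid
Product: 4 5,7-dihydroxy-2,2-dimethylchroman-4-one, via aryl enone 3 (not isolated)
Conditions: MeSO3H, P2O5 (Eaton's reagent), 1.0 equiv of 2, 70 °C, 1 h; ice water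
Reagents that add atoms: none
Why: Friedel–Crafts acylation of the threefold-symmetric, highly activated arene gives enone 3, whose ortho-OH adds 6-endo-trig to the β,β-dimethyl enone (intramolecular oxa-Michael addition) to close the pyranone ring, and no stereocentre arises because C2 carries two methyl groups.

Step 2
Reactants: 4 5,7-dihydroxy-2,2-dimethylchroman-4-one
Product: 5 2,2-dimethylchroman-5,7-diol
Conditions: Zn(Hg), conc. HCl, EtOH–H2O, reflux
Reagents that add atoms: none
Why: Clemmensen reduction is reliable for ortho/para-hydroxyaryl ketones (as in acylresorcinol to alkylresorcinol) and takes C4=O to CH2 while the phenols and the tertiary aryl ether are inert to Zn/HCl.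

Step 3
Reactants: 5 2,2-dimethylchroman-5,7-diol
Product: 6 5,7-bis(methoxymethoxy)-2,2-dimethylchroman
Conditions: NaH (2.4 equiv), MOMCl (2.4 equiv), DMF, 0 °C to rt
Reagents that add atoms: chloromethyl methyl ether (MOMCl), COCCl
Why: Williamson-type O-alkylation of both phenoxides (neither is hydrogen-bonded to a carbonyl after step 2) installs two base-stable, lithium-coordinating MOM ethers.

Step 4
Reactants: 7 1-(5-bromo-2-hydroxyphenyl)ethan-1-one; 8 acetone
Product: 10 6-bromo-2,2-dimethylchroman-4-one, via bromoaryl enone 9 (not isolated)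
Conditions: pyrrolidine (0.5 equiv), acetone (5 equiv), MeOH, reflux
Reagents that add atoms: none
Why: Kabbe condensation, in which a pyrrolidine-mediated (enamine/iminium) crossed aldol condensation with acetone gives enone 9 and the ortho-phenol then closes the ring by 6-endo-trig intramolecular oxa-Michael addition, with no stereocentre because C2 is gem-dimethyl.

Step 5
Reactants: 10 6-bromo-2,2-dimethylchroman-4-one
Product: 12 6-bromo-2,2-dimethylchroman, via chroman-4-ol 11 (not isolated)
Conditions: Et3SiH (3 equiv), TFA, rt to 50 °C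
Reagents that add atoms: none
Why: ionic hydrogenation (Kursanov–Parnes), in which hydride transfer to the protonated ketone gives racemic alcohol 11 that ionises to a benzylic cation stabilised by the ortho ring oxygen and takes a second hydride, erasing the transient stereocentre while Ar–Br and the ether survive.

Step 6
Reactants: 13 acryloyl chloride; 14 N,O-dimethylhydroxylamine hydrochloride
Product: 15 N-methoxy-N-methylacrylamide
Conditions: K2CO3 (2 equiv), CH2Cl2/H2O, 0 °C
Reagents that add atoms: none
Why: Schotten–Baumann N-acylation of the free-based hydroxylamine is much faster at 0 °C than aza-Michael addition or hydrolysis of the acid chloride.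

Step 7
Reactants: 12 6-bromo-2,2-dimethylchroman; 15 N-methoxy-N-methylacrylamide
Product: 16 (E)-3-(2,2-dimethylchroman-6-yl)-N-methoxy-N-methylacrylamide
Conditions: Pd(OAc)2 (2 mol%), P(o-tol)3 (4 mol%), NaOAc, DMA, 120 °C
Reagents that add atoms: none
Why: Mizoroki–Heck reaction, in which oxidative addition of Ar–Br, syn-carbopalladation at the terminal alkene carbon and syn-β-hydride elimination give the (E)-cinnamamide, whose geometry is irrelevant because the alkene is hydrogenated next.

Step 8
Reactants: 16 (E)-3-(2,2-dimethylchroman-6-yl)-N-methoxy-N-methylacrylamide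
Product: 17 3-(2,2-dimethylchroman-6-yl)-N-methoxy-N-methylpropanamide
Conditions: H2 (1 atm), 10% Pd/C, EtOAc, rt
Reagents that add atoms: none
Why: catalytic hydrogenation of the conjugated C=C is fast at 1 atm, while the amide N–O bond, the arene and the ether survive these mild conditions.

Step 9
Reactants: 6 5,7-bis(methoxymethoxy)-2,2-dimethylchroman; 17 3-(2,2-dimethylchroman-6-yl)-N-methoxy-N-methylpropanamide
Product: 20 1-[5,7-bis(methoxymethoxy)-2,2-dimethylchroman-6-yl]-3-(2,2-dimethylchroman-6-yl)propan-1-one, via C6 aryllithium 18 (not isolated), via lithium hemiaminal 19 (not isolated)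
Conditions: 6 (1.3 equiv), n-BuLi (1.25 equiv), TMEDA, THF, 0 °C, 1 h; then 17 (1.0 equiv), −78 to 0 °C; sat. aq NH4Cl
Reagents that add atoms: none
Why: directed ortho-metalation occurs at C6, the only position flanked by two chelating OMOM groups (C8 has one OMOM and the hindered ring oxygen), and the aryllithium then undergoes nucleophilic acyl substitution on the Weinreb amide through the chelated adduct 19, which releases the ketone only on quench so no over-addition occurs and its stereocentre is lost.

Step 10
Reactants: 20 1-[5,7-bis(methoxymethoxy)-2,2-dimethylchroman-6-yl]-3-(2,2-dimethylchroman-6-yl)propan-1-one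
Product: 21 1-(5,7-dihydroxy-2,2-dimethylchroman-6-yl)-3-(2,2-dimethylchroman-6-yl)propan-1-one (CNP0080574.0)
Conditions: conc. HCl (cat.), MeOH, 50 °C
Reagents that add atoms: none
Why: acid-catalysed MOM ether cleavage (acetal exchange to methanol) frees both phenols, while the tertiary chroman ethers and the saturated ketone are stable and, with no enone present, no flavanone-type cyclisation can occur.

**Compound list**
1 | phloroglucinol (benzene-1,3,5-triol) | Oc1cc(O)cc(O)c1 | starting material
2 | 3-methylbut-2-enoic acid (3,3-dimethylacrylic acid) | CC(C)=CC(=O)O | starting material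
3 | 3-methyl-1-(2,4,6-trihydroxyphenyl)but-2-en-1-one (aryl enone, formed in the flask) | CC(C)=CC(=O)c1c(O)cc(O)cc1O | intermediate
4 | 5,7-dihydroxy-2,2-dimethylchroman-4-one | CC1(C)CC(=O)c2c(O)cc(O)cc2O1 | intermediate
5 | 2,2-dimethylchroman-5,7-diol | CC1(C)CCc2c(O)cc(O)cc2O1 | intermediate
6 | 5,7-bis(methoxymethoxy)-2,2-dimethylchroman | CC1(C)CCc2c(OCOC)cc(OCOC)cc2O1 | intermediate
7 | 1-(5-bromo-2-hydroxyphenyl)ethan-1-one (5'-bromo-2'-hydroxyacetophenone) | CC(=O)c1cc(Br)ccc1O | starting material
8 | acetone | CC(C)=O | starting material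
9 | 1-(5-bromo-2-hydroxyphenyl)-3-methylbut-2-en-1-one (bromoaryl enone, formed in the flask) | CC(C)=CC(=O)c1cc(Br)ccc1O | intermediate
10 | 6-bromo-2,2-dimethylchroman-4-one | CC1(C)CC(=O)c2cc(Br)ccc2O1 | intermediate
11 | 6-bromo-2,2-dimethylchroman-4-ol (racemic, formed in the flask) | CC1(C)CC(O)c2cc(Br)ccc2O1 | intermediate
12 | 6-bromo-2,2-dimethylchroman | CC1(C)CCc2cc(Br)ccc2O1 | intermediate
13 | acryloyl chloride | C=CC(=O)Cl | starting material
14 | N,O-dimethylhydroxylamine hydrochloride | CNOC.Cl | starting material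
15 | N-methoxy-N-methylacrylamide | C=CC(=O)N(C)OC | intermediate
16 | (E)-3-(2,2-dimethylchroman-6-yl)-N-methoxy-N-methylacrylamide | CC1(C)CCc2cc(/C=C/C(=O)N(C)OC)ccc2O1 | intermediate
17 | 3-(2,2-dimethylchroman-6-yl)-N-methoxy-N-methylpropanamide | CC1(C)CCc2cc(CCC(=O)N(C)OC)ccc2O1 | intermediate
18 | [5,7-bis(methoxymethoxy)-2,2-dimethylchroman-6-yl]lithium (formed in the flask) | CC1(C)CCc2c(OCOC)c([Li])c(OCOC)cc2O1 | intermediate
19 | lithium 1-[5,7-bis(methoxymethoxy)-2,2-dimethylchroman-6-yl]-3-(2,2-dimethylchroman-6-yl)-1-[methoxy(methyl)amino]propan-1-olate (racemic tetrahedral adduct, formed in the flask) | CC1(C)CCc2cc(CCC(O[Li])(N(C)OC)c3c(OCOC)cc4c(c3OCOC)CCC(C)(C)O4)ccc2O1 | intermediate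
20 | 1-[5,7-bis(methoxymethoxy)-2,2-dimethylchroman-6-yl]-3-(2,2-dimethylchroman-6-yl)propan-1-one | CC1(C)CCc2cc(CCC(=O)c3c(OCOC)cc4c(c3OCOC)CCC(C)(C)O4)ccc2O1 | intermediate
21 | 1-(5,7-dihydroxy-2,2-dimethylchroman-6-yl)-3-(2,2-dimethylchroman-6-yl)propan-1-one (achiral) | CC1(C)CCc2cc(CCC(=O)c3c(O)cc4c(c3O)CCC(C)(C)O4)ccc2O1 | target

**Step count**
Total steps: 10.
Longest linear sequence: 6 (steps 4, 5, 7, 8, 9, 10). The other two branches are steps 1–3 and step 6.

**Three steps most likely to fail, with fallbacks**

Step 9 (lithiation and Weinreb acylation). The hindered, doubly ortho-oxygenated aryllithium may enolise amide 17 instead of adding to it. The fallback sets out from 17 (and 6) and comes back at 20. Reduce 17 with DIBAL-H (THF, −78 °C) to 3-(2,2-dimethylchroman-6-yl)propanal F1. Add aryllithium 18, made from 6 as before, to this far more electrophilic aldehyde to give racemic 1-[5,7-bis(methoxymethoxy)-2,2-dimethylchroman-6-yl]-3-(2,2-dimethylchroman-6-yl)propan-1-ol F2. Oxidise F2 with Dess–Martin periodinane (CH2Cl2, NaHCO3) to ketone 20.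

Step 2 (Clemmensen reduction). The hydrogen-bonded, vinylogous-ester-like carbonyl may reduce incompletely or give pinacol-type dimers. The fallback sets out from 4 and comes back at 6. Protect first (NaH, MOMCl, DMF) to 5,7-bis(methoxymethoxy)-2,2-dimethylchroman-4-one F3. Reduce the now unchelated ketone with NaBH4 (MeOH) to racemic 5,7-bis(methoxymethoxy)-2,2-dimethylchroman-4-ol F4. Treat with MsCl/Et3N (CH2Cl2, 0 °C to rt); the transient 5,7-bis(methoxymethoxy)-2,2-dimethylchroman-4-yl methanesulfonate F5 eliminates in the flask to 5,7-bis(methoxymethoxy)-2,2-dimethyl-2H-chromene F6. Hydrogenate (H2, Pd/C, EtOAc) to reach 6.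

Step 7 (Heck reaction). The aryl bromide is electron-rich (para-alkoxy), so oxidative addition may be slow and the acrylamide may polymerise. The fallback sets out from 12 and comes back at 16. Bromine–lithium exchange (n-BuLi, THF, −78 °C) gives (2,2-dimethylchroman-6-yl)lithium F7, which is formylated with DMF to 2,2-dimethylchroman-6-carbaldehyde F8. Horner–Wadsworth–Emmons olefination with diethyl [2-[methoxy(methyl)amino]-2-oxoethyl]phosphonate (NaH, THF, 0 °C) gives the (E)-acrylamide 16.

**Further compounds**
F1 | step 9 | 3-(2,2-dimethylchroman-6-yl)propanal | CC1(C)CCc2cc(CCC=O)ccc2O1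
F2 | step 9 | 1-[5,7-bis(methoxymethoxy)-2,2-dimethylchroman-6-yl]-3-(2,2-dimethylchroman-6-yl)propan-1-ol (racemic) | CC1(C)CCc2cc(CCC(O)c3c(OCOC)cc4c(c3OCOC)CCC(C)(C)O4)ccc2O1
F3 | step 2 | 5,7-bis(methoxymethoxy)-2,2-dimethylchroman-4-one | CC1(C)CC(=O)c2c(OCOC)cc(OCOC)cc2O1
F4 | step 2 | 5,7-bis(methoxymethoxy)-2,2-dimethylchroman-4-ol (racemic) | CC1(C)CC(O)c2c(OCOC)cc(OCOC)cc2O1
F5 | step 2 | 5,7-bis(methoxymethoxy)-2,2-dimethylchroman-4-yl methanesulfonate (racemic, not isolated) | CC1(C)CC(OS(C)(=O)=O)c2c(OCOC)cc(OCOC)cc2O1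
F6 | step 2 | 5,7-bis(methoxymethoxy)-2,2-dimethyl-2H-chromene | CC1(C)C=Cc2c(OCOC)cc(OCOC)cc2O1
F7 | step 7 | (2,2-dimethylchroman-6-yl)lithium (not isolated) | CC1(C)CCc2cc([Li])ccc2O1
F8 | step 7 | 2,2-dimethylchroman-6-carbaldehyde | CC1(C)CCc2cc(C=O)ccc2O1
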